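## Structural features

The target is an achiral diaryl ether. Two benzoic acid rings, each with an n-heptyl chain ortho to its carboxyl group, are joined through one oxygen between C4 of ring A and C2' of ring B. Ring A is a salicylic acid (C1 CO2H, C2 OH, C4 ether oxygen, C6 heptyl, H at C3 and C5). Ring B carries C1' CO2H, the ether oxygen at C2', OMe at C4' and heptyl at C6'. The target has no stereocentre and no stereogenic double bond, so the only adjacent stereocentres in the plan, C1 and C6 of the cyclohexenone stage of ring A, are temporary. The fragile groups are the two electron-rich, doubly ortho-substituted carboxylic acids: they lose CO2 on heating or in acid (ring A most readily), and the 2-aryloxybenzoic acid of ring B can close to a xanthone in dehydrating acid, so both acids must be released last under neutral conditions. The real difficulty is twofold: the C4–O–C2' bond lies next to a carboxyl group between two hindered, electron-rich arenes, and three phenol-type oxygens of the same family must end up different (OH, OMe, OAr). The key step uses the fact that ring A is one dehydrogenation above a 2-oxocyclohex-3-ene-1-carboxylate, whose C2–C3–C4–C5 segment with the oxygen on C4 is a 3-aryloxybut-2-enoate and whose C1–C6 segment with the chain is a dec-2-enoate. The ether bond can therefore be made by adding the ring-B phenol to an sp carbon before ring A exists, and O2 (ketone) and O4 (aryl ether) are already different in the ring that forms.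

## Logic of the disconnections

**20 ⇒ 19.** The two acid O–H bonds are traced back to O–CH2Ph bonds, and no skeletal bond is cut. The cut stands here because both acids decarboxylate easily and should appear only at room temperature under neutral conditions. The gain is that all earlier chemistry handles neutral esters. The demand is that 19 contains nothing else reducible and is free of selenium residues that would poison the catalyst.

**19 ⇒ 16.** Ring A is lowered by one oxidation level: the C2 phenol becomes a ketone, C1 and C6 become sp3 CH and C5 becomes CH2. This turns a 1,2,4,6-tetrasubstituted arene into a β-keto ester and vinylogous ester that carbonyl chemistry can assemble. The cost is two throw-away stereocentres. The forward step must start at C1, the most acidic position, pass through 17 and 18, and be mild enough to leave the C4–OAr vinylogous ester uncleaved.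

**16 ⇒ 11 + 13.** C5–C6 (Michael bond) and C1–C2 (Dieckmann bond) are cut.
- This is the only cut that opens ring A into two acyclic unsaturated esters while leaving the C4–O–C2' bond intact, so the molecule falls into two pieces of similar size.
- The forward step needs γ-deprotonation of 11 in preference to the ring-B benzylic CH2. It also needs γ-attack in a 1,4-sense and a dienolate (14) that lasts until 13 arrives.
- Three features of 11 are chosen for this. The E geometry keeps C-methyl and ester cis. The ester that is lost is methyl, the least hindered, so closure of 15 is fast and the alkoxide is neutralised at once by the product.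
- The ring-B ester stays benzyl. An acid-labile hindered ester would force an acidic endgame on decarboxylation-prone acids, and a free carboxylate would add to the β-carbon of the crotonate.

**13 ⇒ 1 + 12.** The C2=C3 double bond is cut. A phosphonate olefination gives the E-enoate in one step from a cheap C8 aldehyde and brings in the ring-A benzyl ester. The only demand is E selectivity, although geometry has little consequence because C6 is later flattened.

**11 ⇒ 9 + 10.** The vinyl carbon–oxygen bond (the future C4–O bond) is cut. A hindered diaryl ether coupling thus becomes a conjugate addition of a phenol to an ynoate. The forward step must give the E isomer. It must also protonate the carbanion formed by the addition faster than that carbanion can attack the neighbouring ester.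

**9 ⇒ 8.** The O–CH3 bond at C4' is cut. The two hydroxyl groups of 8 differ intrinsically: one is chelated to the ester carbonyl and hindered, the other is free. No protecting group is needed, only control of the amount of alkylating agent.

**8 ⇒ 6.** Ring B is also lowered by one oxidation level, to a cyclohexane-1,3-dione carboxylate. This exposes a 1,5-dicarbonyl relationship. The forward aromatisation (through 7) must spare the benzyl ester.

**6 ⇒ 3 + 4.** C1'–C6' (Michael bond) and C2'–C3' (Claisen bond) are cut. Ring B opens into a malonate and an enone, and all four substituents arrive in their final positions. One equivalent of base is needed, and the acidity of the 1,3-dione drives the closure of 5.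

**3 ⇒ 1 + 2.** The C3=C4 double bond of the enone is cut. The same C8 aldehyde then serves both rings. A stabilised ylide needs no base, which avoids self-condensation of the aldehyde.

## Other disconnections considered

**Alternative 1:**
- *Cut:* the C6'–heptyl and C1'–carboxyl bonds of ring B.
- *Forward key step:* iodine–magnesium exchange on the iodo sulfonate A1 and loss of the sulfonate would give the C1'–C6' aryne. Heptylmagnesium bromide A2 would add at C6', and carboxylation of the C1' arylmagnesium would give acid A3.
- *In favour:* two adjacent carbon substituents go in during one operation. The regiochemistry rests on a sound element, since the C2' aryloxy group directs the nucleophile to the distal aryne carbon and stabilises the carbanion next to oxygen. That control is at least as well founded as the γ-selectivity on which the chosen plan relies. No redox adjustment is needed, the two acids emerge differentiated, and the chain could be varied late; on these points it is the better plan.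
- *Against:* the diaryl ether is already present in A1, so the hardest bond is only pushed back to an arene C–O coupling. That coupling would have to be run beside, or before the installation of, an aryl iodide flanked by two oxygens. An alkyl Grignard reagent with β-hydrogens can reduce the aryne as well as add to it. An excess of it must also coexist with the ring-A ester while the mixture warms. A3 then needs acid to remove the tert-butyl and methoxymethyl groups, the conditions under which the ring-A salicylic acid loses its carboxyl group.
- *Comparison:* both key steps form two bonds, but this one closes no ring. Ring A with its chain must still be built separately, so the total count would be higher than nine steps. The chosen plan makes the ether under mild conditions and ends neutrally.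

**Alternative 2:**
- *Cut:* C2'–C3' and C1'–C6'.
- *Forward key step:* Diels–Alder addition of 6-heptyl-4-methoxypyran-2-one A4 to the ring-A aryloxypropiolate A5, then decarboxylative cycloreversion of the bridged lactone, to give the tribenzyl compound A6.
- *In favour:* ring B arrives aromatic with all four substituents placed and needs no oxidation step. The polarity is matched, since the nucleophilic C3 of A4 meets the β-carbon of the ynoate. The step is neutral, so acylation of a carbanion and loss of aryloxide cannot occur. A6 is a single hydrogenolysis from the target, so the endgame is shorter than in the chosen plan. A4 should be available in two or three routine steps.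
- *Against:* A5 belongs to a rare class of push–pull ynol ether esters. The usual entries to aryl alkynyl ethers use strongly basic eliminations and metalations that the ring-A benzyl ester would not tolerate. The oxygen donor lowers the dienophilicity of the triple bond. The new C1'–C6' bond joins a heptyl-bearing and an ester-bearing carbon. The addition would therefore need high temperature, where alkynyl aryl ethers are thermally unreliable.
- *Comparison:* it equals the chosen plan in bonds formed and rings closed and is better in redox economy. It is weaker in access to its key partner: 11 comes from one mild addition, whereas A5 has no comparably safe preparation.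

**Alternative 3:**
- *Cut:* C3'–C4', C1'–C2' and C4'–C5'.
- *Forward key step:* a tertiary amine would dehydrochlorinate acid chloride A7 to the ester-bearing vinylketene A8. A8 would add [2+2] to the ring-A ethynyl ether A9. On heating, the cyclobutenone would open (4π) and reclose (6π) to the ring-B phenol A10.
- *In favour:* the [2+2] orientation of ketenes with ynol ethers is dependable. The cascade is neutral and thermal. The C4' oxygen appears as the only free phenol, so its methylation is unambiguous, a differentiation as clean as in the chosen plan. Ring B again needs no separate dehydrogenation, which is better.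
- *Against:* A8 is also an acylketene, and acylketenes tend to react with electron-rich alkynes as oxadienes and to dimerise. The base can take a γ-proton of A7 from the methyl group or from the chain CH2, and only the first leads to ring B. A9 has the same preparative problem as other aryl alkynyl ethers in the presence of an ester. Generating vinylketenes from acid chlorides is also the least developed variant of this benzannulation.
- *Comparison:* after A10, a methylation and a hydrogenolysis remain, the same two operations that follow 16. The step count after the key step is therefore equal, but the way to A7 and A9 would be longer and less secure than the way to 11 and 13.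

Key step: step 7

Remark on the chemistry: all chiral intermediates (5, 6, 7, 15, 16, 17) are racemic. Where two centres are drawn, the SMILES shows one enantiomer of the stated relative configuration. Compounds 6 and 16 are written as keto tautomers although they are largely enolised. In 11 the descriptor E means aryloxy trans, and C-methyl cis, to the ester group.

## Steps

Step 1
Reactants: 1 octanal; 2 1-(triphenyl-λ5-phosphanylidene)propan-2-one
Product: 3 (3E)-undec-3-en-2-one
Conditions: CH2Cl2, reflux
Reagents that add atoms: none
Why: Wittig olefination with a ketone-stabilised ylide, which should give the E-enone. No external base is present, so the enolisable aldehyde should not self-condense.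

Step 2
Reactants: 3 (3E)-undec-3-en-2-one; 4 dibenzyl malonate
Product: 6 benzyl (1R*,6S*)-6-heptyl-2,4-dioxocyclohexane-1-carboxylate (racemic trans isomer), via Michael adduct 5 (not isolated)
Conditions: NaH (1.1 equiv), THF, 0 °C to reflux; then 1 M HCl
Reagents that add atoms: none
Why: Tandem Michael addition and Dieckmann-type Claisen cyclisation, the classical entry to 5-alkyldihydroresorcinol carboxylates: the malonate anion adds to C4 of 3, the methyl ketone enolate of 5 closes on one benzyl ester, and deprotonation of the acidic 1,3-dione drives the closure. C6 forms without control (racemate) and C1 equilibrates to the trans isomer. Both centres vanish in step 3.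

Step 3
Reactants: 6 benzyl (1R*,6S*)-6-heptyl-2,4-dioxocyclohexane-1-carboxylate
Product: 8 benzyl 2-heptyl-4,6-dihydroxybenzoate, via bromodione 7 (not isolated)
Conditions: Br2 (1.0 equiv), DMF, 0 °C, then 80 °C
Reagents that add atoms: bromine, BrBr (the bromine atom stands in 7 only and is lost again)
Why: Bromination–dehydrobromination aromatisation of a dihydroresorcinol carboxylate: the enol is brominated to 7, and on warming bromine transposition, loss of HBr and tautomerisation should give the resorcinol. DMF buffers the HBr, and 80 °C lies well below the temperature at which bromide dealkylates such esters.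

Step 4
Reactants: 8 benzyl 2-heptyl-4,6-dihydroxybenzoate
Product: 9 benzyl 2-heptyl-6-hydroxy-4-methoxybenzoate
Conditions: MeI (1.1 equiv), K2CO3 (1.1 equiv), acetone, rt to 40 °C
Reagents that add atoms: iodomethane, CI
Why: Williamson ether synthesis. The hydroxyl group ortho to the ester is chelated to the carbonyl, less acidic and hindered, so a slight excess of iodomethane should alkylate only the para hydroxyl group.

Step 5
Reactants: 9 benzyl 2-heptyl-6-hydroxy-4-methoxybenzoate; 10 methyl but-2-ynoate
Product: 11 benzyl 2-heptyl-4-methoxy-6-{[(2E)-4-methoxy-4-oxobut-2-en-2-yl]oxy}benzoate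
Conditions: 10 (1.5 equiv), DABCO (0.2 equiv), MeCN, 60 °C
Reagents that add atoms: none
Why: Amine-catalysed oxa-Michael addition of a phenol to an ynoate. Neutral phenol is always present to protonate the allenolate as it forms, which should suppress attack on the neighbouring benzyl ester. Reversible addition of catalyst and phenoxide should equilibrate the double bond to the more stable E isomer.

Step 6
Reactants: 1 octanal; 12 benzyl (diethoxyphosphoryl)acetate
Product: 13 benzyl (2E)-dec-2-enoate
Conditions: NaH (1.05 equiv), THF, 0 °C to rt
Reagents that add atoms: none
Why: Horner–Wadsworth–Emmons olefination of an unbranched aldehyde with a stabilised phosphonate anion, which should be E-selective. The phosphate by-product is removed with water.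

Step 7
Reactants: 11 benzyl 2-heptyl-4-methoxy-6-{[(2E)-4-methoxy-4-oxobut-2-en-2-yl]oxy}benzoate; 13 benzyl (2E)-dec-2-enoate
Product: 16 benzyl (1R*,6S*)-4-{2-[(benzyloxy)carbonyl]-3-heptyl-5-methoxyphenoxy}-6-heptyl-2-oxocyclohex-3-ene-1-carboxylate (racemic trans isomer), via lithium dienolate 14 (not isolated), via acyclic ester enolate 15 (not isolated)
Conditions: LDA (1.05 equiv, commercial solution), THF, −78 °C, 10 min; 13 (1.1 equiv), −78 °C to 0 °C; AcOH quench
Reagents that add atoms: lithium diisopropylamide, [Li+].CC(C)[N-]C(C)C (lithium stands in 14 and 15 only)
Why: Proposed new method: LDA takes a proton from the C-methyl group of 11, which the E geometry places cis to the ester carbonyl (lithium coordination steers the base there) and which, as the vinylogous α-position of an ester, is clearly more acidic than the secondary benzylic CH2 of ring B, so one equivalent of base should give only the U-shaped dienolate 14. The γ-carbon of 14 adds in a 1,4-sense to C3 of 13 (bond C5–C6) to give ester enolate 15, and on warming 15 attacks the methyl ester carbonyl, held cis by the regenerated E double bond, in a 6-(enolexo)-exo-trig Dieckmann closure (bond C1–C2) that expels methoxide and forms the only new ring. The methoxide at once removes the C1 proton of the β-keto ester, which makes the sequence irreversible and, by turning the enone into an enolate, shields C4 from addition–elimination and the benzyl esters from transesterification. The closest known reaction type is the Michael–Dieckmann (anionic [4+2]) annulation of 3-alkoxycrotonate dienolates with α,β-unsaturated esters to 3-alkoxycyclohex-2-enones; the new element is the aryloxy group, a far better leaving group that here also carries an ortho ester. γ-Selectivity is expected as in the alkoxy series, because the 3-oxygen raises the coefficient at the γ-carbon and only the γ-adduct can drain away through ring closure. Loss of aryloxide from 14 is disfavoured stereoelectronically, since the C–O bond lies in the nodal plane of the dienolate π system, and acylation of 14 by the ring-B ester is countered by the donor-deactivated, doubly ortho-substituted nature of that carbonyl together with a short ageing time at −78 °C before 13 is added. C6 is created in the Michael step with no controlling element (racemate), and C1, flanked by two carbonyl groups, equilibrates to the trans, diequatorial relation to C6; both centres disappear in step 8, so no stereoselectivity is required.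

Step 8
Reactants: 16 benzyl (1R*,6S*)-4-{2-[(benzyloxy)carbonyl]-3-heptyl-5-methoxyphenoxy}-6-heptyl-2-oxocyclohex-3-ene-1-carboxylate
Product: 19 benzyl 2-{4-[(benzyloxy)carbonyl]-3-heptyl-5-hydroxyphenoxy}-6-heptyl-4-methoxybenzoate, via selenide 17 (not isolated), via dienone tautomer 18 (not isolated)
Conditions: PhSeCl (1.1 equiv), pyridine (1.2 equiv), CH2Cl2, 0 °C; wash; then 30% H2O2 (2.5 equiv), CH2Cl2, 0 °C to rt
Reagents that add atoms: benzeneselenenyl chloride, Cl[Se]c1ccccc1 (the PhSe group stands in 17 only)
Why: α-Selenenylation of a β-keto ester followed by selenoxide syn-elimination. The enol should be attacked at C1 on the face opposite the heptyl group, which puts selenium cis to H6 as the syn-elimination requires. The C1=C6 double bond so formed gives 18, the keto tautomer of a phenol, which enolises at once to the ring-A salicylate and erases both stereocentres.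

Step 9
Reactants: 19 benzyl 2-{4-[(benzyloxy)carbonyl]-3-heptyl-5-hydroxyphenoxy}-6-heptyl-4-methoxybenzoate
Product: 20 4-(2-carboxy-3-heptyl-5-methoxyphenoxy)-2-heptyl-6-hydroxybenzoic acid (target)
Conditions: H2 (1 atm), 10% Pd/C, EtOAc, rt; evaporation below 30 °C
Reagents that add atoms: none
Why: Catalytic hydrogenolysis of both benzyl esters under neutral conditions at room temperature, the mildest way to release decarboxylation-prone hydroxybenzoic acids. The diaryl ether, methyl ether and alkyl chains are inert.

## Compound list

1 | octanal | CCCCCCCC=O | starting material
2 | 1-(triphenyl-λ5-phosphanylidene)propan-2-one | CC(=O)C=P(c1ccccc1)(c1ccccc1)c1ccccc1 | starting material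
3 | (3E)-undec-3-en-2-one | CCCCCCC/C=C/C(C)=O | intermediate
4 | dibenzyl malonate | O=C(CC(=O)OCc1ccccc1)OCc1ccccc1 | starting material
5 | dibenzyl 2-(2-oxoundecan-4-yl)propanedioate (racemic, not isolated) | CCCCCCCC(CC(C)=O)C(C(=O)OCc1ccccc1)C(=O)OCc1ccccc1 | intermediate
6 | benzyl (1R*,6S*)-6-heptyl-2,4-dioxocyclohexane-1-carboxylate (racemic, trans, largely enolised) | O=C1CC(=O)C[C@H](CCCCCCC)[C@H]1C(=O)OCc1ccccc1 | intermediate
7 | benzyl 3-bromo-6-heptyl-2,4-dioxocyclohexane-1-carboxylate (stereoisomer mixture, enolised, not isolated) | CCCCCCCC1CC(=O)C(Br)C(=O)C1C(=O)OCc1ccccc1 | intermediate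
8 | benzyl 2-heptyl-4,6-dihydroxybenzoate | CCCCCCCc1cc(O)cc(O)c1C(=O)OCc1ccccc1 | intermediate
9 | benzyl 2-heptyl-6-hydroxy-4-methoxybenzoate | CCCCCCCc1cc(OC)cc(O)c1C(=O)OCc1ccccc1 | intermediate
10 | methyl but-2-ynoate | CC#CC(=O)OC | starting material
11 | benzyl 2-heptyl-4-methoxy-6-{[(2E)-4-methoxy-4-oxobut-2-en-2-yl]oxy}benzoate | C/C(Oc1cc(OC)cc(CCCCCCC)c1C(=O)OCc1ccccc1)=C\C(=O)OC | intermediate
12 | benzyl (diethoxyphosphoryl)acetate | CCOP(=O)(OCC)CC(=O)OCc1ccccc1 | starting material
13 | benzyl (2E)-dec-2-enoate | CCCCCCC/C=C/C(=O)OCc1ccccc1 | intermediate
14 | lithium dienolate of 11 (lithium 3-aryloxy-1-methoxybuta-1,3-dien-1-olate, enolate geometry not defined, not isolated) | [Li+].[O-]C(OC)=CC(=C)Oc1cc(OC)cc(CCCCCCC)c1C(=O)OCc1ccccc1 | intermediate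
15 | C6 lithium enolate of 7-benzyl 1-methyl (2E)-3-{2-[(benzyloxy)carbonyl]-3-heptyl-5-methoxyphenoxy}-5-heptylhept-2-enedioate (racemic, not isolated) | [Li+].[O-]C(OCc1ccccc1)=CC(CCCCCCC)C/C(Oc1cc(OC)cc(CCCCCCC)c1C(=O)OCc1ccccc1)=C\C(=O)OC | intermediate
16 | benzyl (1R*,6S*)-4-{2-[(benzyloxy)carbonyl]-3-heptyl-5-methoxyphenoxy}-6-heptyl-2-oxocyclohex-3-ene-1-carboxylate (racemic, trans) | O=C1C=C(Oc2cc(OC)cc(CCCCCCC)c2C(=O)OCc2ccccc2)C[C@H](CCCCCCC)[C@H]1C(=O)OCc1ccccc1 | intermediate
17 | benzyl (1R*,6S*)-4-{2-[(benzyloxy)carbonyl]-3-heptyl-5-methoxyphenoxy}-6-heptyl-2-oxo-1-(phenylselanyl)cyclohex-3-ene-1-carboxylate (racemic, PhSe trans to heptyl, not isolated) | O=C1C=C(Oc2cc(OC)cc(CCCCCCC)c2C(=O)OCc2ccccc2)C[C@H](CCCCCCC)[C@]1([Se]c1ccccc1)C(=O)OCc1ccccc1 | intermediate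
18 | benzyl 4-{2-[(benzyloxy)carbonyl]-3-heptyl-5-methoxyphenoxy}-2-heptyl-6-oxocyclohexa-1,4-diene-1-carboxylate (not isolated) | O=C1C=C(Oc2cc(OC)cc(CCCCCCC)c2C(=O)OCc2ccccc2)CC(CCCCCCC)=C1C(=O)OCc1ccccc1 | intermediate
19 | benzyl 2-{4-[(benzyloxy)carbonyl]-3-heptyl-5-hydroxyphenoxy}-6-heptyl-4-methoxybenzoate | CCCCCCCc1cc(Oc2cc(OC)cc(CCCCCCC)c2C(=O)OCc2ccccc2)cc(O)c1C(=O)OCc1ccccc1 | intermediate
20 | 4-(2-carboxy-3-heptyl-5-methoxyphenoxy)-2-heptyl-6-hydroxybenzoic acid | CCCCCCCc1cc(Oc2cc(OC)cc(CCCCCCC)c2C(=O)O)cc(O)c1C(=O)O | target

## Step count and least certain steps

Total step count: 9. Longest linear sequence: 8 (steps 1, 2, 3, 4, 5, 7, 8, 9). Step 6 is a one-step side branch.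

**Step 7 (key step, Proposed new method).**
- *What may go wrong:* the dienolate may be consumed before it meets the sluggish β-alkyl acceptor. One path is Claisen-type acylation at the neighbouring ring-B ester through a six-membered transition state. The other is fragmentation with loss of the stabilised aryloxide, which is a much better leaving group than the alkoxide of the known cases.
- *Secondary risks:* proton transfer from the γ-position of 13, attack through the α-carbon, and a second Michael addition of 15 to surplus 13.
- *Fallback with known chemistry:* it sets out from 9 and 8 and returns at 19. Compound 9 is converted with Tf2O and pyridine in CH2Cl2 into benzyl 2-heptyl-4-methoxy-6-{[(trifluoromethyl)sulfonyl]oxy}benzoate F1. F1 is then joined to the unchelated, more acidic 4-hydroxyl group of 8 by palladium-catalysed C–O coupling (Pd(OAc)2, t-BuXPhos, K3PO4, toluene, 100 °C). The ortho ester of F1 assists oxidative addition to zerovalent palladium and the reductive elimination. Steps 5 to 8 then drop out.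

**Step 5.**
- *What may go wrong:* the addition may be slow, because the phenol is chelated and the β-carbon of the ynoate is substituted. Forcing it invites incomplete E/Z equilibration and cyclisation of the intermediate carbanion onto the adjacent ester.
- *Fallback:* it sets out from 9 and returns at 16. The ynoate is replaced by the much more electrophilic ethyl buta-2,3-dienoate (DABCO cat., CH2Cl2, rt), whose central carbon accepts phenols at room temperature. Isomerisation into conjugation should give benzyl 2-{[(2E)-4-ethoxy-4-oxobut-2-en-2-yl]oxy}-6-heptyl-4-methoxybenzoate F2. F2 takes the place of 11 in step 7 and loses ethoxide instead of methoxide.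

**Step 8.**
- *What may go wrong:* selenenylation may occur on the wrong face, leaving no hydrogen syn to selenium, or at C3. Peroxide may add to and cleave the C4 vinylogous aryl ester while C1 is blocked. The peroxyseleninic acid formed from surplus H2O2 may over-oxidise the new phenol.
- *Fallback:* it sets out from 16 and returns at 19, replacing α-functionalisation and elimination by hydride abstraction from a silyloxydiene. TBSOTf and Et3N in CH2Cl2 should give benzyl 2-[(tert-butyldimethylsilyl)oxy]-4-{2-[(benzyloxy)carbonyl]-3-heptyl-5-methoxyphenoxy}-6-heptylcyclohexa-1,3-diene-1-carboxylate F3. DDQ in toluene at room temperature should aromatise F3 to benzyl 2-{4-[(benzyloxy)carbonyl]-3-[(tert-butyldimethylsilyl)oxy]-5-heptylphenoxy}-6-heptyl-4-methoxybenzoate F4. TBAF buffered with AcOH then releases 19.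

**Step 3.**
- *What may go wrong:* the activated resorcinol may be brominated on the ring. The benzyl ester may be partly dealkylated by bromide in the acidic medium, with decarboxylation following.
- *Fallback:* it sets out from 6 and returns at 8, and drives that ester loss to completion on purpose. Br2 in DMF, then heating at 160 °C, should give 5-heptylbenzene-1,3-diol F5. Carboxylation of F5 with MeOMgOCO2Me (methoxymagnesium methyl carbonate) in DMF at 120 °C should give 2-heptyl-4,6-dihydroxybenzoic acid F6. Selective alkylation of the carboxylate of F6 (BnBr, KHCO3, DMF, rt) then gives 8.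

## Further compounds

F1 | step 7 | benzyl 2-heptyl-4-methoxy-6-{[(trifluoromethyl)sulfonyl]oxy}benzoate | CCCCCCCc1cc(OC)cc(OS(=O)(=O)C(F)(F)F)c1C(=O)OCc1ccccc1
F2 | step 5 | benzyl 2-{[(2E)-4-ethoxy-4-oxobut-2-en-2-yl]oxy}-6-heptyl-4-methoxybenzoate | C/C(Oc1cc(OC)cc(CCCCCCC)c1C(=O)OCc1ccccc1)=C\C(=O)OCC
F3 | step 8 | benzyl 2-[(tert-butyldimethylsilyl)oxy]-4-{2-[(benzyloxy)carbonyl]-3-heptyl-5-methoxyphenoxy}-6-heptylcyclohexa-1,3-diene-1-carboxylate (racemic) | CCCCCCCC1CC(Oc2cc(OC)cc(CCCCCCC)c2C(=O)OCc2ccccc2)=CC(O[Si](C)(C)C(C)(C)C)=C1C(=O)OCc1ccccc1
F4 | step 8 | benzyl 2-{4-[(benzyloxy)carbonyl]-3-[(tert-butyldimethylsilyl)oxy]-5-heptylphenoxy}-6-heptyl-4-methoxybenzoate | CCCCCCCc1cc(Oc2cc(OC)cc(CCCCCCC)c2C(=O)OCc2ccccc2)cc(O[Si](C)(C)C(C)(C)C)c1C(=O)OCc1ccccc1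
F5 | step 3 | 5-heptylbenzene-1,3-diol | CCCCCCCc1cc(O)cc(O)c1
F6 | step 3 | 2-heptyl-4,6-dihydroxybenzoic acid | CCCCCCCc1cc(O)cc(O)c1C(=O)O
A1 | alternative 1 | tert-butyl 4-{3-[(4-chlorobenzenesulfonyl)oxy]-2-iodo-5-methoxyphenoxy}-2-heptyl-6-(methoxymethoxy)benzoate | CCCCCCCc1cc(Oc2cc(OC)cc(OS(=O)(=O)c3ccc(Cl)cc3)c2I)cc(OCOC)c1C(=O)OC(C)(C)C
A2 | alternative 1 | heptylmagnesium bromide | CCCCCCC[Mg]Br
A3 | alternative 1 | 2-{4-[(tert-butoxy)carbonyl]-3-heptyl-5-(methoxymethoxy)phenoxy}-6-heptyl-4-methoxybenzoic acid | CCCCCCCc1cc(Oc2cc(OC)cc(CCCCCCC)c2C(=O)O)cc(OCOC)c1C(=O)OC(C)(C)C
A4 | alternative 2 | 6-heptyl-4-methoxy-2H-pyran-2-one | CCCCCCCc1cc(OC)cc(=O)o1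
A5 | alternative 2 | benzyl 2-(benzyloxy)-4-{[3-(benzyloxy)-3-oxoprop-1-yn-1-yl]oxy}-6-heptylbenzoate | CCCCCCCc1cc(OC#CC(=O)OCc2ccccc2)cc(OCc2ccccc2)c1C(=O)OCc1ccccc1
A6 | alternative 2 | benzyl 2-{3-(benzyloxy)-4-[(benzyloxy)carbonyl]-5-heptylphenoxy}-6-heptyl-4-methoxybenzoate | CCCCCCCc1cc(Oc2cc(OC)cc(CCCCCCC)c2C(=O)OCc2ccccc2)cc(OCc2ccccc2)c1C(=O)OCc1ccccc1
A7 | alternative 3 | benzyl 2-(chlorocarbonyl)-3-methyldec-2-enoate (double-bond geometry not defined) | CCCCCCCC(C)=C(C(=O)Cl)C(=O)OCc1ccccc1
A8 | alternative 3 | benzyl 3-methylidene-2-(oxomethylidene)decanoate | CCCCCCCC(=C)C(=C=O)C(=O)OCc1ccccc1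
A9 | alternative 3 | benzyl 2-(benzyloxy)-4-(ethynyloxy)-6-heptylbenzoate | CCCCCCCc1cc(OC#C)cc(OCc2ccccc2)c1C(=O)OCc1ccccc1
A10 | alternative 3 | benzyl 2-{3-(benzyloxy)-4-[(benzyloxy)carbonyl]-5-heptylphenoxy}-6-heptyl-4-hydroxybenzoate | CCCCCCCc1cc(Oc2cc(O)cc(CCCCCCC)c2C(=O)OCc2ccccc2)cc(OCc2ccccc2)c1C(=O)OCc1ccccc1
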